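The plan cuts ring C at C2–C3 and at C4–C4a, so that C3 and C4 become a two-carbon bridge slipped between the C2 stereocentre and ring A. The precursor is the (R)-diazomethyl ketone 9, in which C2 (already bearing O1, ring A and ring B) is still bonded to the future C4. Photolysis triggers a Wolff rearrangement: C2 shifts with retention to the diazo carbon (C2–C3), and the ketene carbon C4 then acylates C4a of the electron-rich ring A (C4–C4a), closing ring C. The step exploits the 1,3-relation of C2 and C4 across C3 and the two equivalent, strongly nucleophilic carbons ortho to O1 in the symmetric phloroglucinol ring A.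

Key step: step 7

Assumption: in step 4 the antipode of the spirobisoxazoline ligand that delivers the R ester is used (to be fixed on the first run); ester 3 and the prenylstannane are taken as catalogue compounds.

Step 1
Reactants: 1 phloroglucinol (benzene-1,3,5-triol)
Product: 2 3,5-bis(methoxymethoxy)phenol
Conditions: MOMCl (2.0 equiv), i-Pr2NEt (2.2 equiv), DMF, 0 to 25 °C
Reagents that add atoms: chloromethyl methyl ether (MOMCl), COCCl
Why: Base-mediated O-alkylation of the phenol by the chloromethyl ether (Williamson-type MOM ether formation) should give the bis-ether as the main part of a statistical mixture, from which the mono- and tris-ethers are removed by chromatography.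

Step 2
Reactants: 3 methyl 2-(3-bromo-4-methoxyphenyl)acetate
Product: 4 methyl 2-[4-methoxy-3-(3-methylbut-2-en-1-yl)phenyl]acetate
Conditions: Pd(PPh3)4 (5 mol%), tributyl(3-methylbut-2-en-1-yl)stannane, DMF, 100 °C
Reagents that add atoms: tributyl(3-methylbut-2-en-1-yl)stannane, CCCC[Sn](CCCC)(CCCC)CC=C(C)C
Why: Stille cross-coupling, in which oxidative addition of zerovalent palladium into the aryl C–Br bond, transmetalation from the allylic stannane and reductive elimination at the unsubstituted allyl terminus should give the linear prenyl arene while the ester stays inert.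

Step 3
Reactants: 4 methyl 2-[4-methoxy-3-(3-methylbut-2-en-1-yl)phenyl]acetate
Product: 5 methyl 2-diazo-2-[4-methoxy-3-(3-methylbut-2-en-1-yl)phenyl]acetate
Conditions: p-ABSA, DBU, MeCN, 0 to 25 °C
Reagents that add atoms: 4-acetamidobenzenesulfonyl azide (p-ABSA), CC(=O)Nc1ccc(cc1)S(=O)(=O)N=[N+]=[N-]
Why: Regitz diazo transfer, in which the DBU-generated benzylic ester enolate attacks the terminal nitrogen of the sulfonyl azide and releases the sulfonamide to give the donor/acceptor diazo ester.

Step 4
Reactants: 5 methyl 2-diazo-2-[4-methoxy-3-(3-methylbut-2-en-1-yl)phenyl]acetate; 2 3,5-bis(methoxymethoxy)phenol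
Product: 6 methyl (2R)-2-[3,5-bis(methoxymethoxy)phenoxy]-2-[4-methoxy-3-(3-methylbut-2-en-1-yl)phenyl]acetate
Conditions: PdCl2(PhCN)2 (5 mol%), chiral spirobisoxazoline ligand (6 mol%), NaBArF (12 mol%), 5 Å MS, CHCl3, 25 °C
Reagents that add atoms: none
Why: Enantioselective carbene insertion into the phenol O–H bond, in which the cationic palladium carbene is attacked by the phenol oxygen and the chiral ligand controls the face of the following 1,2-proton shift, should form the O1–C2 bond and set the R configuration at the future C2.

Step 5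
Reactants: 6 methyl (2R)-2-[3,5-bis(methoxymethoxy)phenoxy]-2-[4-methoxy-3-(3-methylbut-2-en-1-yl)phenyl]acetate
Product: 7 (2R)-2-[3,5-bis(methoxymethoxy)phenoxy]-2-[4-methoxy-3-(3-methylbut-2-en-1-yl)phenyl]acetic acid
Conditions: LiOH·H2O, THF/H2O (3:1), 0 °C; then 1 M HCl to pH 3, 0 °C
Reagents that add atoms: lithium hydroxide, [Li+].[OH-]
Why: Saponification of the methyl ester at low temperature, where acyl substitution should outrun enolisation of the benzylic α-C–H so that the R configuration is kept, the brief mild acidification sparing the MOM ethers.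

Step 6
Reactants: 7 (2R)-2-[3,5-bis(methoxymethoxy)phenoxy]-2-[4-methoxy-3-(3-methylbut-2-en-1-yl)phenyl]acetic acid
Product: 9 (3R)-3-[3,5-bis(methoxymethoxy)phenoxy]-1-diazo-3-[4-methoxy-3-(3-methylbut-2-en-1-yl)phenyl]propan-2-one, via mixed isobutyl carbonic anhydride 8 (not isolated)
Conditions: i-BuOCOCl, N-methylmorpholine, THF, –20 °C; then CH2N2, Et2O, –20 to 0 °C
Reagents that add atoms: diazomethane, C=[N+]=[N-]; isobutyl chloroformate, CC(C)COC(=O)Cl (its atoms stay only in intermediate 8)
Why: Acylation of diazomethane by the mixed carbonic anhydride (first half of an Arndt–Eistert sequence) under weak-base, low-temperature conditions that should not enolise the α-stereocentre.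

Step 7
Reactants: 9 (3R)-3-[3,5-bis(methoxymethoxy)phenoxy]-1-diazo-3-[4-methoxy-3-(3-methylbut-2-en-1-yl)phenyl]propan-2-one
Product: 11 (2S)-5,7-bis(methoxymethoxy)-2-[4-methoxy-3-(3-methylbut-2-en-1-yl)phenyl]-2,3-dihydro-4H-chromen-4-one, via ketene 10 (not isolated)
Conditions: hν (405 nm LEDs), PhMe (0.01 M), 25 °C; then 80 °C in the dark
Reagents that add atoms: none
Why: Proposed new method: excitation of the diazo ketone expels N2 with a concerted 1,2-shift of C2 from the carbonyl carbon to the diazo carbon (Wolff rearrangement, new C2–C3 bond), and the ketene 10 is then attacked at its sp carbon C4 by C4a of ring A, a proton shift from the arenium carbon to C3 giving the aryl ketone (Friedel–Crafts-type C-acylation, new C4–C4a bond). The closest known reaction types are the Arndt–Eistert homologation, the thermal addition of tethered electron-rich π bonds to alkylketenes and the acid-mediated cyclisation of 3-aryloxypropanoic acids to chroman-4-ones; the capture of a Wolff ketene by a tethered phloroglucinol ether without a promoter is the part that is not established. Ring C closes in a six-membered mode by attack of C4a on C4, exo with respect to the C4=O bond and with the C3=C4 bond inside the new ring. No stereocentre is created: C2 migrates with retention, so the 3R diazo ketone should give the 2S flavanone, the descriptor changing only because the CIP ranks of ring B and the former carbonyl carbon are exchanged. The step needs the 1,2-shift to beat carbene side reactions, which direct long-wavelength excitation of an acyclic diazomethyl ketone favours, and C-acylation to beat ketene dimerisation, which high dilution and the position of C4a ortho or para to three oxygens favour; the two carbons ortho to O1 are equivalent, so no regiochemical question arises, and the unactivated ortho carbons of ring B cannot compete. The neutral medium should leave the MOM ethers, the prenyl alkene and the benzylic C2–O1 bond intact.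

Step 8
Reactants: 11 (2S)-5,7-bis(methoxymethoxy)-2-[4-methoxy-3-(3-methylbut-2-en-1-yl)phenyl]-2,3-dihydro-4H-chromen-4-one
Product: 12 4'-O-methyllicoflavanone, (2S)-5,7-dihydroxy-2-[4-methoxy-3-(3-methylbut-2-en-1-yl)phenyl]-2,3-dihydro-4H-chromen-4-one
Conditions: HCl (1.25 M in MeOH), 40 °C
Reagents that add atoms: none
Why: Acid-catalysed transacetalisation of both MOM ethers to methanol should free the 5- and 7-hydroxyls, while the C-prenyl group (ortho to a methyl ether, so unable to cyclise) and the C2 stereocentre should survive dilute acid at mild temperature.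

Compound list
1 | phloroglucinol (benzene-1,3,5-triol) | Oc1cc(O)cc(O)c1 | starting material
2 | 3,5-bis(methoxymethoxy)phenol | COCOc1cc(O)cc(OCOC)c1 | intermediate
3 | methyl 2-(3-bromo-4-methoxyphenyl)acetate | COC(=O)Cc1ccc(OC)c(Br)c1 | starting material
4 | methyl 2-[4-methoxy-3-(3-methylbut-2-en-1-yl)phenyl]acetate | COC(=O)Cc1ccc(OC)c(CC=C(C)C)c1 | intermediate
5 | methyl 2-diazo-2-[4-methoxy-3-(3-methylbut-2-en-1-yl)phenyl]acetate | COC(=O)C(=[N+]=[N-])c1ccc(OC)c(CC=C(C)C)c1 | intermediate
6 | methyl (2R)-2-[3,5-bis(methoxymethoxy)phenoxy]-2-[4-methoxy-3-(3-methylbut-2-en-1-yl)phenyl]acetate | COC(=O)[C@H](Oc1cc(OCOC)cc(OCOC)c1)c1ccc(OC)c(CC=C(C)C)c1 | intermediate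
7 | (2R)-2-[3,5-bis(methoxymethoxy)phenoxy]-2-[4-methoxy-3-(3-methylbut-2-en-1-yl)phenyl]acetic acid | OC(=O)[C@H](Oc1cc(OCOC)cc(OCOC)c1)c1ccc(OC)c(CC=C(C)C)c1 | intermediate
8 | mixed anhydride of acid 7 with isobutyl hydrogen carbonate (2R) | CC(C)COC(=O)OC(=O)[C@H](Oc1cc(OCOC)cc(OCOC)c1)c1ccc(OC)c(CC=C(C)C)c1 | intermediate
9 | (3R)-3-[3,5-bis(methoxymethoxy)phenoxy]-1-diazo-3-[4-methoxy-3-(3-methylbut-2-en-1-yl)phenyl]propan-2-one | [N-]=[N+]=CC(=O)[C@H](Oc1cc(OCOC)cc(OCOC)c1)c1ccc(OC)c(CC=C(C)C)c1 | intermediate
10 | ketene, (3S)-3-[3,5-bis(methoxymethoxy)phenoxy]-3-[4-methoxy-3-(3-methylbut-2-en-1-yl)phenyl]prop-1-en-1-one | O=C=C[C@H](Oc1cc(OCOC)cc(OCOC)c1)c1ccc(OC)c(CC=C(C)C)c1 | intermediate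
11 | (2S)-5,7-bis(methoxymethoxy)-2-[4-methoxy-3-(3-methylbut-2-en-1-yl)phenyl]-2,3-dihydro-4H-chromen-4-one | COc1ccc([C@@H]2CC(=O)c3c(OCOC)cc(OCOC)cc3O2)cc1CC=C(C)C | intermediate
12 | 4'-O-methyllicoflavanone, (2S)-5,7-dihydroxy-2-[4-methoxy-3-(3-methylbut-2-en-1-yl)phenyl]-2,3-dihydro-4H-chromen-4-one | COc1ccc([C@@H]2CC(=O)c3c(O)cc(O)cc3O2)cc1CC=C(C)C | target

Total step count: 8. Longest linear sequence: 7 steps (3 to 12, steps 2 to 8); step 1 prepares the ring A phenol that joins in step 4.

Steps most likely to fail

Step 7. After the 1,2-shift the ketene may dimerise, or be captured by adventitious water, faster than it acylates ring A without a promoter. Carbene-type pathways may also divert part of the material. The fallback sets out from 9 and comes back at 11, forming the two bonds in two operations of known type. Photolysis of 9 (405 nm) in THF/H2O should give, by Wolff rearrangement and hydration of ketene 10, the homologous (3S)-3-[3,5-bis(methoxymethoxy)phenoxy]-3-[4-methoxy-3-(3-methylbut-2-en-1-yl)phenyl]propanoic acid F1. Treatment with trifluoroacetic anhydride in CH2Cl2 at 0 °C should convert it into the mixed trifluoroacetic anhydride F2, which is not isolated. This should cyclise by intramolecular Friedel–Crafts acylation at C4a, the classical chroman-4-one closure of 3-aryloxypropanoic acids, to give 11.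

Step 4. The proton shift may proceed with poor facial control for this bulky, electron-rich phenol, or the electrophilic carbene may alkylate a ring carbon of 2 instead of its oxygen. The fallback sets out from 5 and comes back at 6; it makes the C2–O1 bond by substitution with inversion instead of carbene insertion into the phenol. Asymmetric insertion of 5 into the O–H bond of water (CuCl, NaBArF, chiral spirobisoxazoline ligand, H2O, CHCl3), a known reaction of α-aryl-α-diazoacetates, should give methyl (2S)-2-hydroxy-2-[4-methoxy-3-(3-methylbut-2-en-1-yl)phenyl]acetate F3. A Mitsunobu reaction of F3 with phenol 2 (PPh3, DIAD, PhMe, 0 °C) should then give 6 with inversion at the carbinol carbon.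

Step 6. The acidic benzylic α-C–H may enolise in the activated acid (mixed anhydride, or a ketene formed from it), so that configurational purity is lost before or in the diazo ketone. The fallback moves the stereochemical control to the end: it sets out from 11 of eroded enantiomeric purity (what such material gives in step 7) and comes back at 11. A kinetic resolution by asymmetric transfer hydrogenation, known for racemic flavanones (RuCl(p-cymene)(TsDPEN), HCO2H/Et3N, with the ligand antipode that reduces the 2R ketone), should convert the unwanted (2R)-5,7-bis(methoxymethoxy)-2-[4-methoxy-3-(3-methylbut-2-en-1-yl)phenyl]-2,3-dihydro-4H-chromen-4-one F4 into the cis alcohol (2R,4R)-5,7-bis(methoxymethoxy)-2-[4-methoxy-3-(3-methylbut-2-en-1-yl)phenyl]-3,4-dihydro-2H-chromen-4-ol F5. F5 is removed by chromatography, leaving the 2S ketone 11.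

Further compounds
F1 | step 7 | (3S)-3-[3,5-bis(methoxymethoxy)phenoxy]-3-[4-methoxy-3-(3-methylbut-2-en-1-yl)phenyl]propanoic acid | OC(=O)C[C@H](Oc1cc(OCOC)cc(OCOC)c1)c1ccc(OC)c(CC=C(C)C)c1
F2 | step 7 | mixed anhydride of F1 with trifluoroacetic acid (3S) | O=C(OC(=O)C[C@H](Oc1cc(OCOC)cc(OCOC)c1)c1ccc(OC)c(CC=C(C)C)c1)C(F)(F)F
F3 | step 4 | methyl (2S)-2-hydroxy-2-[4-methoxy-3-(3-methylbut-2-en-1-yl)phenyl]acetate | COC(=O)[C@@H](O)c1ccc(OC)c(CC=C(C)C)c1
F4 | step 6 | (2R)-5,7-bis(methoxymethoxy)-2-[4-methoxy-3-(3-methylbut-2-en-1-yl)phenyl]-2,3-dihydro-4H-chromen-4-one | COc1ccc([C@H]2CC(=O)c3c(OCOC)cc(OCOC)cc3O2)cc1CC=C(C)C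
F5 | step 6 | (2R,4R)-5,7-bis(methoxymethoxy)-2-[4-methoxy-3-(3-methylbut-2-en-1-yl)phenyl]-3,4-dihydro-2H-chromen-4-ol | COc1ccc([C@H]2C[C@@H](O)c3c(OCOC)cc(OCOC)cc3O2)cc1CC=C(C)C
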